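**Retrosynthetic overview**

1. Chain numbering C1–C7: C1 on ring A (2,4-dihydroxy-3-methoxyphenyl), C3 the ketone carbon, C7 on ring B (4-methoxyphenyl). Target 16 ⇐ (E)-6-ene bis(benzyl ether) 15 by one hydrogenation.
2. Key disconnection C4–C5: 15 ⇐ 4-methoxycinnamyl β-keto ester 13 by palladium-catalysed decarboxylative allylation. This copies the presumed diarylheptanoid biosynthesis, where the β-keto acid built from the first C6–C3 unit and malonate is joined at the malonate carbon C4 to the second C6–C3 unit with loss of CO2. Here C5 enters at the alcohol oxidation level and arrives as CH2.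
3. Enabling feature: C4 lies between the C3 carbonyl and the C5–C6–C7 chain that ends on ring B. C4 can therefore carry a carboxyl group (activating group and ester tether in one, expelled as CO2), and C5–C7 with ring B form a cinnamyl unit whose η3-allylpalladium is attacked at C5.
4. 13 ⇐ acid 9 + Meldrum's acid 5 (C3–C4 bond, malonate equivalent) + alcohol 11; 9 ⇐ 2-methoxyresorcinol 1 by benzylation, formylation and reductive Knoevenagel homologation.
5. No ring is formed in the route: ring A comes from 1 and ring B from 11.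

Key step: step 6

Remark on the chemistry: 16 has no stereocentre; the open keto-phenol is taken as the target, although it may equilibrate with its cyclic 2-chromanol hemiketal. Compounds 1, 5 and 11 are taken as purchased.

**Step 1**
Reactants: 1 2-methoxyresorcinol (2-methoxybenzene-1,3-diol)
Product: 2 1,3-bis(benzyloxy)-2-methoxybenzene
Conditions: BnBr (2.4 equiv), K2CO3 (3 equiv), DMF, 60 °C
Reagents that add atoms: benzyl bromide, BrCc1ccccc1
Why: Williamson ether synthesis on both phenoxides of the symmetric diol should give the bis(benzyl ether), whose protecting groups withstand steps 2–6 and leave in the final hydrogenation.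

**Step 2**
Reactants: 2 1,3-bis(benzyloxy)-2-methoxybenzene
Product: 4 2,4-bis(benzyloxy)-3-methoxybenzaldehyde, via aryl iminium chloride 3 (not isolated)
Conditions: POCl3 (1.5 equiv), DMF, 0 → 75 °C; then ice–water
Reagents that add atoms: N,N-dimethylformamide, CN(C)C=O; water, O
Why: Vilsmeier–Haack formylation should occur at C4 of 2 (identical with C6 by symmetry), the position ortho to one benzyloxy group and para to the other, whereas C5 is activated only by the twisted central methoxy group, as in the formylation of 1,2,3-trialkoxybenzenes.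

**Step 3**
Reactants: 4 2,4-bis(benzyloxy)-3-methoxybenzaldehyde; 5 Meldrum's acid (2,2-dimethyl-1,3-dioxane-4,6-dione)
Product: 9 3-[2,4-bis(benzyloxy)-3-methoxyphenyl]propanoic acid, via arylidene Meldrum's acid 6 (not isolated), via benzyl Meldrum's acid 7 (not isolated), via benzylmalonic acid 8 (not isolated)
Conditions: HCO2H–Et3N (5:2), 95 °C
Reagents that add atoms: none
Why: Knoevenagel condensation, conjugate hydride transfer from formate to the strongly electrophilic arylidene Meldrum's acid and hydrolysis with decarboxylation run in one pot (reductive Knoevenagel homologation) and should give the saturated acid without hydrogenolysis of the benzyl ethers.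

**Step 4**
Reactants: 9 3-[2,4-bis(benzyloxy)-3-methoxyphenyl]propanoic acid; 5 Meldrum's acid
Product: 10 5-{3-[2,4-bis(benzyloxy)-3-methoxyphenyl]-1-hydroxypropylidene}-2,2-dimethyl-1,3-dioxane-4,6-dione (acyl Meldrum's acid, enol form)
Conditions: DCC (1.2 equiv), DMAP (1.5 equiv), CH2Cl2, 0 °C → rt
Reagents that add atoms: none
Why: C-acylation of Meldrum's acid by the carbodiimide-activated acid forms the C3–C4 bond, with the cyclic malonate playing the part of malonyl-CoA, and the product is stabilised as its hydrogen-bonded enol.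

**Step 5**
Reactants: 10 acyl Meldrum's acid; 11 (E)-3-(4-methoxyphenyl)prop-2-en-1-ol (4-methoxycinnamyl alcohol)
Product: 13 (2E)-3-(4-methoxyphenyl)prop-2-en-1-yl 5-[2,4-bis(benzyloxy)-3-methoxyphenyl]-3-oxopentanoate, via acylketene 12 (not isolated)
Conditions: toluene, 90 °C
Reagents that add atoms: none
Why: thermal fragmentation of the acyl Meldrum's acid with loss of acetone and CO2 gives the acylketene, which the primary allylic alcohol should trap as the β-keto ester without added acid or base.

**Step 6**
Reactants: 13 (2E)-3-(4-methoxyphenyl)prop-2-en-1-yl 5-[2,4-bis(benzyloxy)-3-methoxyphenyl]-3-oxopentanoate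
Product: 15 (6E)-1-[2,4-bis(benzyloxy)-3-methoxyphenyl]-7-(4-methoxyphenyl)hept-6-en-3-one, via C4-allylated keto acid 14 (not isolated)
Conditions: Pd(PPh3)4 (5 mol %), THF, 25–40 °C, degassed
Reagents that add atoms: none
Why: Pd(0) ionises the allylic C–O bond of 13 to an η3-(4-methoxycinnamyl)palladium cation and the β-keto carboxylate; C-allylation at the doubly activated C4 gives acid 14, which loses CO2 to the ketone (should CO2 leave first, the same bond forms from the regiodefined C3–C4 palladium enolate). The closest known reaction type is the Tsuji–Saegusa decarboxylative allylation of allyl β-keto esters (palladium-catalysed Carroll rearrangement), which is well precedented for allyl and cinnamyl esters. No ring is closed and no stereocentre remains, as the C4 centre of 14 is lost with CO2; the E geometry of C6=C7 follows from the syn-η3-allyl complex. Site selectivity at the allyl unit (C5 against C7) is needed and is secured by ring B, since attack at the unsubstituted terminus keeps the styrene conjugation and avoids the aryl-bearing carbon. Site selectivity in the ketone (C4 against C2) is secured by the carboxyl group, which marks C4 as the only activated carbon. Single against double allylation is favoured by the built-in 1:1 ratio of allyl unit and nucleophile, and the benzyl ethers keep the phenols from acting as proton sources or O-nucleophiles.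

**Step 7**
Reactants: 15 (6E)-1-[2,4-bis(benzyloxy)-3-methoxyphenyl]-7-(4-methoxyphenyl)hept-6-en-3-one
Product: 16 1-(2,4-dihydroxy-3-methoxyphenyl)-7-(4-methoxyphenyl)heptan-3-one
Conditions: H2 (1 atm), 10% Pd/C, EtOAc–EtOH, rt
Reagents that add atoms: none
Why: heterogeneous hydrogenation should saturate the styrenic C6=C7 bond and cleave both aryl benzyl ethers by hydrogenolysis in one operation, while the dialkyl ketone and the aryl methyl ethers are inert under neutral conditions at 1 atm.

**Compound list**

1 | 2-methoxyresorcinol (2-methoxybenzene-1,3-diol) | COc1c(O)cccc1O | starting material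
2 | 1,3-bis(benzyloxy)-2-methoxybenzene | COc1c(OCc2ccccc2)cccc1OCc1ccccc1 | intermediate
3 | N-{[2,4-bis(benzyloxy)-3-methoxyphenyl]methylidene}-N-methylmethanaminium chloride (aryl iminium chloride) | C[N+](C)=Cc1ccc(OCc2ccccc2)c(OC)c1OCc1ccccc1.[Cl-] | intermediate
4 | 2,4-bis(benzyloxy)-3-methoxybenzaldehyde | O=Cc1ccc(OCc2ccccc2)c(OC)c1OCc1ccccc1 | intermediate
5 | Meldrum's acid (2,2-dimethyl-1,3-dioxane-4,6-dione) | CC1(C)OC(=O)CC(=O)O1 | starting material
6 | 5-[2,4-bis(benzyloxy)-3-methoxybenzylidene]-2,2-dimethyl-1,3-dioxane-4,6-dione (arylidene Meldrum's acid) | CC1(C)OC(=O)C(=Cc2ccc(OCc3ccccc3)c(OC)c2OCc2ccccc2)C(=O)O1 | intermediate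
7 | 5-[2,4-bis(benzyloxy)-3-methoxybenzyl]-2,2-dimethyl-1,3-dioxane-4,6-dione (benzyl Meldrum's acid) | CC1(C)OC(=O)C(Cc2ccc(OCc3ccccc3)c(OC)c2OCc2ccccc2)C(=O)O1 | intermediate
8 | 2-[2,4-bis(benzyloxy)-3-methoxybenzyl]malonic acid (benzylmalonic acid) | OC(=O)C(Cc1ccc(OCc2ccccc2)c(OC)c1OCc1ccccc1)C(=O)O | intermediate
9 | 3-[2,4-bis(benzyloxy)-3-methoxyphenyl]propanoic acid | OC(=O)CCc1ccc(OCc2ccccc2)c(OC)c1OCc1ccccc1 | intermediate
10 | 5-{3-[2,4-bis(benzyloxy)-3-methoxyphenyl]-1-hydroxypropylidene}-2,2-dimethyl-1,3-dioxane-4,6-dione (acyl Meldrum's acid) | CC1(C)OC(=O)C(=C(O)CCc2ccc(OCc3ccccc3)c(OC)c2OCc2ccccc2)C(=O)O1 | intermediate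
11 | (E)-3-(4-methoxyphenyl)prop-2-en-1-ol (4-methoxycinnamyl alcohol) | COc1ccc(/C=C/CO)cc1 | starting material
12 | 5-[2,4-bis(benzyloxy)-3-methoxyphenyl]pent-1-ene-1,3-dione (acylketene) | O=C=CC(=O)CCc1ccc(OCc2ccccc2)c(OC)c1OCc1ccccc1 | intermediate
13 | (2E)-3-(4-methoxyphenyl)prop-2-en-1-yl 5-[2,4-bis(benzyloxy)-3-methoxyphenyl]-3-oxopentanoate | COc1ccc(/C=C/COC(=O)CC(=O)CCc2ccc(OCc3ccccc3)c(OC)c2OCc2ccccc2)cc1 | intermediate
14 | 5-[2,4-bis(benzyloxy)-3-methoxyphenyl]-2-[(2E)-3-(4-methoxyphenyl)prop-2-en-1-yl]-3-oxopentanoic acid (racemic, C4-allylated keto acid) | COc1ccc(/C=C/CC(C(=O)O)C(=O)CCc2ccc(OCc3ccccc3)c(OC)c2OCc2ccccc2)cc1 | intermediate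
15 | (6E)-1-[2,4-bis(benzyloxy)-3-methoxyphenyl]-7-(4-methoxyphenyl)hept-6-en-3-one | COc1ccc(/C=C/CCC(=O)CCc2ccc(OCc3ccccc3)c(OC)c2OCc2ccccc2)cc1 | intermediate
16 | 1-(2,4-dihydroxy-3-methoxyphenyl)-7-(4-methoxyphenyl)heptan-3-one | COc1ccc(CCCCC(=O)CCc2ccc(O)c(OC)c2O)cc1 | target

**Step count and risks**

Total step count: 7. Longest linear sequence: 7 steps (1 → 16); 5 and 11 enter as purchased compounds.

Steps most likely to fail:

1. Step 6. Allyl and proton transfer between ionised partners may lead to double allylation at C4 alongside unallylated ketone, and attack at C7 would give the branched isomer. The fallback forms the same C4–C5 bond by a directed aldol reaction. It sets out from 10: hydrolysis with double decarboxylation (AcOH–H2O, reflux) should give 4-[2,4-bis(benzyloxy)-3-methoxyphenyl]butan-2-one F1. Its kinetic lithium enolate (LDA, THF, −78 °C, deprotonation at the methyl group C4) is added to purchased 3-(4-methoxyphenyl)propanal F2 to give racemic 1-[2,4-bis(benzyloxy)-3-methoxyphenyl]-5-hydroxy-7-(4-methoxyphenyl)heptan-3-one F3. Acid-catalysed dehydration (TsOH cat., toluene, 80 °C) should give (4E)-1-[2,4-bis(benzyloxy)-3-methoxyphenyl]-7-(4-methoxyphenyl)hept-4-en-3-one F4. Hydrogenation of F4 under the conditions of step 7 comes back to the route at 16.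

2. Step 5. The acidic acyl Meldrum's acid may ionise the acid-labile 4-methoxycinnamyl alcohol or its ester at 90 °C, with ether formation, allylic transposition or C-cinnamylation. The fallback replaces the hot acidic ketene trapping by a cold, base-mediated crossed Claisen condensation. It sets out from 11 and 9: acetylation of 11 (Ac2O, pyridine, rt) gives (2E)-3-(4-methoxyphenyl)prop-2-en-1-yl acetate F5, and 9 with carbonyldiimidazole (THF, rt) gives 1-{3-[2,4-bis(benzyloxy)-3-methoxyphenyl]propanoyl}imidazole F6. Addition of F6 to the lithium enolate of F5 (LiHMDS, 2.2 equiv, THF, −78 °C) should give the β-keto ester and comes back to the route at 13.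

3. Step 7. Once the 2-O-benzyl group is lost, the free phenol may add to the C3 ketone and the hemiketal may be reduced to a 2-substituted chroman, or hydrogenolysis of the flanked 2-O-benzyl ether may stall. The fallback separates the two events and removes the benzyl groups without hydrogen. It sets out from 15: homogeneous hydrogenation (H2, RhCl(PPh3)3, benzene–EtOH, rt) should saturate only C6=C7 and give 1-[2,4-bis(benzyloxy)-3-methoxyphenyl]-7-(4-methoxyphenyl)heptan-3-one F7. Acidolytic debenzylation (TFA, pentamethylbenzene as cation scavenger, rt, aqueous work-up) comes back to the route at 16.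

**Further compounds**

F1 | step 6 | 4-[2,4-bis(benzyloxy)-3-methoxyphenyl]butan-2-one | CC(=O)CCc1ccc(OCc2ccccc2)c(OC)c1OCc1ccccc1
F2 | step 6 | 3-(4-methoxyphenyl)propanal (purchased) | COc1ccc(CCC=O)cc1
F3 | step 6 | 1-[2,4-bis(benzyloxy)-3-methoxyphenyl]-5-hydroxy-7-(4-methoxyphenyl)heptan-3-one (racemic) | COc1ccc(CCC(O)CC(=O)CCc2ccc(OCc3ccccc3)c(OC)c2OCc2ccccc2)cc1
F4 | step 6 | (4E)-1-[2,4-bis(benzyloxy)-3-methoxyphenyl]-7-(4-methoxyphenyl)hept-4-en-3-one | COc1ccc(CC/C=C/C(=O)CCc2ccc(OCc3ccccc3)c(OC)c2OCc2ccccc2)cc1
F5 | step 5 | (2E)-3-(4-methoxyphenyl)prop-2-en-1-yl acetate | COc1ccc(/C=C/COC(C)=O)cc1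
F6 | step 5 | 1-{3-[2,4-bis(benzyloxy)-3-methoxyphenyl]propanoyl}imidazole | O=C(CCc1ccc(OCc2ccccc2)c(OC)c1OCc1ccccc1)n1ccnc1
F7 | step 7 | 1-[2,4-bis(benzyloxy)-3-methoxyphenyl]-7-(4-methoxyphenyl)heptan-3-one | COc1ccc(CCCCC(=O)CCc2ccc(OCc3ccccc3)c(OC)c2OCc2ccccc2)cc1
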